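(The readings are calculated from invented constants; the scatter is artificial.)

Each new flask is charged with 20 mM of E, and the earlier runs, made with other charges, show how much E is lost in a given time and how little of that loss appears as Q.

| flask | E | temperature | remark | time |
|---|---|---|---|---|
| eta | 28 mM | −10 °C | run made earlier |  |
| theta | 44 mM | 12 °C | run made earlier |  |
| south-west | 20 mM |  | at −20 °C throughout | 0.60 h |
| north | 20 mM |  | at 20 °C until 30 min, from then on at −20 °C | 1.0 h |

- eta (time / h: Q / %, E / %): 0.417: 0, 97.5; 0.833: 0, 95.7; 1.33: 1.0, 92.3; 2.00: 0, 87.2; 3.00: 0.8, 82.9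
- theta (time / min: Q / %, E / %): 3.00: 1.1, 93.1; 5.00: 0, 86.6; 8.00: 0, 79.9; 12.0: 0.6, 72.4; 20.0: 1.4, 59.6; 40.0: 9.3, 36.9

(readings scatter by 1 percentage point)

- which of the two ends with the higher amount of Q, in percent of the E charged ("neither" if they lie within 2 percentage points) (south-west / north / neither)
- Q at the end, in percent of the E charged, south-west
- Q at the end, in percent of the E charged, north



Taking the last reading of each run and assuming that the loss is first order, so that the different charges of the two runs do not enter, I read a rate constant of 0.0625 h⁻¹ at −10 °C and 1.50 h⁻¹ at 12 °C, which gives an activation energy of 90.0 kJ mol⁻¹ and so an estimate of 4.22 h⁻¹ at 20 °C and 0.0123 h⁻¹ at −20 °C. I reckon with the dose, the rate constant of E loss at each temperature multiplied by the time spent there and summed over the legs, so that [E] stands at its charge times exp(−dose): for north it comes to 2.11, of which the cold leg adds hardly any, for south-west to 0.00738, and the theta run had reached 0.997 at its last reading.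

Two extreme versions of the flask give me an estimated range for Q. In the first, E lost becomes Q at once, which gives 0.735 % in south-west and 87.9 % in north. In the second, the lag (induction period) of the theta run carries over, with Q assumed to follow the dose whatever the temperature, and in this version north, whose dose is larger than the theta run's, holds at least the 9.3 % read there. North's floor exceeds south-west's ceiling by 8.6 percentage points, more than the margin, so I commit to north, and between floor and ceiling I take the geometric mean, 28.6 %.

The forecast says north, with 0 % for south-west and 25 % for north, a north lower than mine; it reckons Q in north from the hot leg, “then cooling to −20 °C freezes it”.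

The flask gives north, with 0 % in south-west and 29.2 % in north.

    E ⇌ D (K = 1.88, k = 0.00143 s⁻¹, Ea = 95.0 kJ mol⁻¹, ΔH = −34.0 kJ mol⁻¹)
    D → G (k = 0.00230 s⁻¹, Ea = 83.0 kJ mol⁻¹)
    D ⇌ Z (K = 6.40, k = 7.08 × 10⁻⁴ s⁻¹, Ea = 91.0 kJ mol⁻¹, ΔH = −23.0 kJ mol⁻¹)
    G → Q (k = 2.96 × 10⁻⁴ s⁻¹, Ea = 84.0 kJ mol⁻¹)
    Z → J (k = 0.0500 s⁻¹, Ea = 75.0 kJ mol⁻¹)
    J → Q (k = 0.00176 s⁻¹, Ea = 95.0 kJ mol⁻¹)
    (constants at 20 °C)

In south-west the half-life of E by its forward step to D alone is 64 h, far longer than the 0.60 h of the flask, while in north at 20 °C it is 0.13 h, shorter than the hot leg of 30 min. At that change north holds 29.1 % Q beside 45.5 % G, whose half-life by the loss to Q alone at 20 °C is 0.65 h. North's dose puts E at 12.1 % against 13.5 % in the flask. The neighbour of south-west kept at 5 °C takes a dose of 0.345, which puts E at 70.8 % against 69.5 %, and it holds 0.673 % Q.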